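**Retrosynthetic overview**

1. Target 23 comes from its octa-O-benzyl ether 22 by Lewis-acid debenzylation in the last step.
2. 22 comes from diazo ketone 19 and (R)-hydroxy ester 11 by photochemical Wolff contraction of a benzo-fused seven-membered ring, with capture of the ketene by 11. This makes the C8a–C1 bond (aryl shift), the C–O bond of the C1 ester and the C1 stereocentre.
3. The feature on which this rests: C1 of the 1,2-dihydronaphthalene is a benzylic CH on C8a that carries an ester of a chiral secondary alcohol and sits next to the aryl-bearing C2. That is the imprint of an aryl(alkyl)ketene on C1, and so of a 6-diazo-7-aryl-benzo[7]annulen-5-one 8-carboxylate that is one ring atom larger.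
4. 19 comes from ketone 17 by diazo transfer at C6; 17 from diene 16 by ring-closing metathesis (the seven-membered ring is formed first and contracted to six in the key step); 16 from Michael adduct 14, made from chalcone 8 and malonate 13 (C7, the later C2, set by catalytic asymmetric Michael addition).
5. 8 comes from 2,3-dihydroxybenzaldehyde 1 and aldehyde 7. Both lactate units come from danshensu 9: the C3 ester with inversion (Mitsunobu), the C1 ester with retention (ketene capture).

Key step: step 14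

Remark: 9 is used as the free acid. In step 10 the pseudoenantiomer of the cinchona thiourea (quinine- or quinidine-derived) that delivers the (R)-adduct is used; which one it is has to be fixed on a model run.

**Route**

Step 1
Reactants: 1 2,3-dihydroxybenzaldehyde
Product: 2 2,3-bis(benzyloxy)benzaldehyde
Conditions: BnBr (2.3 equiv), K2CO3, DMF, 60 °C
Reagents that add atoms: benzyl bromide BrCc1ccccc1
Why: Williamson etherification of both phenols under carbonate conditions leaves the aldehyde untouched.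

Step 2
Reactants: 2 2,3-bis(benzyloxy)benzaldehyde
Product: 3 6-bromo-2,3-bis(benzyloxy)benzaldehyde
Conditions: NBS (1.05 equiv), DMF, rt, dark
Reagents that add atoms: N-bromosuccinimide BrN1C(=O)CCC1=O
Why: Electrophilic aromatic bromination should go para to the conjugated 3-benzyloxy group (C6), because the 2-benzyloxy group is twisted out of conjugation between its two neighbours, as is known for 2,3-dialkoxybenzaldehydes.

Step 3
Reactants: 3 6-bromo-2,3-bis(benzyloxy)benzaldehyde
Product: 4 1-[6-bromo-2,3-bis(benzyloxy)phenyl]ethanol (racemic)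
Conditions: MeMgBr (1.3 equiv), THF, 0 °C; H2O
Reagents that add atoms: methylmagnesium bromide C[Mg]Br
Why: Grignard addition to the aldehyde is fast at 0 °C, and the aryl bromide does not exchange with MeMgBr.

Step 4
Reactants: 4 1-[6-bromo-2,3-bis(benzyloxy)phenyl]ethanol
Product: 5 1-[6-bromo-2,3-bis(benzyloxy)phenyl]ethanone
Conditions: Dess–Martin periodinane, CH2Cl2, rt
Reagents that add atoms: none
Why: Dess–Martin oxidation of the secondary benzylic alcohol is neutral and spares benzyl ethers and the aryl bromide.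

Step 5
Reactants: 5 1-[6-bromo-2,3-bis(benzyloxy)phenyl]ethanone
Product: 6 1-[2,3-bis(benzyloxy)-6-vinylphenyl]ethanone
Conditions: vinylboronic acid pinacol ester (1.5 equiv), Pd(dppf)Cl2 (3 mol%), K2CO3, dioxane/H2O, 85 °C
Reagents that add atoms: vinylboronic acid pinacol ester C=CB1OC(C)(C)C(C)(C)O1
Why: Suzuki–Miyaura coupling of the aryl bromide, activated by the ortho acyl group, installs the styrene whose inner carbon becomes C9.

Step 6
Reactants: 6 1-[2,3-bis(benzyloxy)-6-vinylphenyl]ethanone; 7 3,4-bis(benzyloxy)benzaldehyde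
Product: 8 (E)-1-[2,3-bis(benzyloxy)-6-vinylphenyl]-3-[3,4-bis(benzyloxy)phenyl]prop-2-en-1-one
Conditions: KOH, EtOH/THF, rt
Reagents that add atoms: none
Why: Claisen–Schmidt condensation of the methyl ketone with a non-enolisable aryl aldehyde gives the E-chalcone by aldol addition and E1cB dehydration.

Step 7
Reactants: 9 (R)-3-(3,4-dihydroxyphenyl)lactic acid (danshensu)
Product: 10 methyl (R)-3-(3,4-dihydroxyphenyl)-2-hydroxypropanoate
Conditions: MeOH, H2SO4 (cat.), 50 °C
Reagents that add atoms: methanol CO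
Why: Fischer esterification of the α-hydroxy acid does not touch the stereocentre or the catechol.

Step 8
Reactants: 10 methyl (R)-3-(3,4-dihydroxyphenyl)-2-hydroxypropanoate
Product: 11 methyl (R)-3-[3,4-bis(benzyloxy)phenyl]-2-hydroxypropanoate
Conditions: BnBr (2.1 equiv), K2CO3, acetone, reflux
Reagents that add atoms: benzyl bromide BrCc1ccccc1
Why: Under carbonate conditions only the phenols are deprotonated, so Williamson benzylation spares the secondary alcohol.

Step 9
Reactants: 11 methyl (R)-3-[3,4-bis(benzyloxy)phenyl]-2-hydroxypropanoate; 12 allyl hydrogen malonate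
Product: 13 allyl (S)-3-[3,4-bis(benzyloxy)phenyl]-1-methoxy-1-oxopropan-2-yl malonate
Conditions: PPh3, DIAD, THF, 0 °C to rt
Reagents that add atoms: none
Why: Mitsunobu esterification displaces the activated secondary alcohol by the carboxylate in an SN2 step, which inverts the carbinol carbon from R to S, the configuration needed in the C3 ester.

Step 10
Reactants: 8 (E)-1-[2,3-bis(benzyloxy)-6-vinylphenyl]-3-[3,4-bis(benzyloxy)phenyl]prop-2-en-1-one; 13 allyl (S)-3-[3,4-bis(benzyloxy)phenyl]-1-methoxy-1-oxopropan-2-yl malonate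
Product: 14 1-allyl 3-[(S)-3-[3,4-bis(benzyloxy)phenyl]-1-methoxy-1-oxopropan-2-yl] 2-{(R)-1-[3,4-bis(benzyloxy)phenyl]-3-[2,3-bis(benzyloxy)-6-vinylphenyl]-3-oxopropyl}malonate (both epimers at the malonate carbon)
Conditions: 13 (1.5 equiv), 9-amino-9-deoxy-epi-cinchona 3,5-bis(trifluoromethyl)phenyl thiourea (10 mol%, pseudoenantiomer as in the remark), toluene, rt
Reagents that add atoms: none
Why: In this organocatalytic asymmetric Michael addition of a malonate to a chalcone the thiourea binds the enone carbonyl and the quinuclidine deprotonates the malonate, so the catalyst fixes the attacked face and sets the benzylic carbon (C7, later C2) as R, while the malonate carbon becomes sp2 later and need not be controlled.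

Step 11
Reactants: 14 Michael adduct
Product: 16 (S)-3-[3,4-bis(benzyloxy)phenyl]-1-methoxy-1-oxopropan-2-yl (S)-3-[3,4-bis(benzyloxy)phenyl]-5-[2,3-bis(benzyloxy)-6-vinylphenyl]-2-methylene-5-oxopentanoate, via malonic half acid 15 (not isolated)
Conditions: Pd(PPh3)4 (5 mol%), morpholine (2.5 equiv), THF, rt; then (CH2O)n, 60 °C
Reagents that add atoms: formaldehyde (as paraformaldehyde) C=O
Why: Pd(0)-catalysed allyl transfer to morpholine (Tsuji–Trost deallylation) frees the malonic half acid, whose Mannich condensation with formaldehyde and decarboxylative loss of the amine (decarboxylative methylenation) gives the α-methylene ester without touching C7.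

Step 12
Reactants: 16 α-methylene ester
Product: 17 (S)-3-[3,4-bis(benzyloxy)phenyl]-1-methoxy-1-oxopropan-2-yl (7S)-3,4-bis(benzyloxy)-7-[3,4-bis(benzyloxy)phenyl]-5-oxo-6,7-dihydro-5H-benzo[7]annulene-8-carboxylate
Conditions: Hoveyda–Grubbs II (5 mol%), 1,4-benzoquinone (10 mol%), toluene (5 mM), 80 °C
Reagents that add atoms: none
Why: Ring-closing metathesis between the styrene and the 1,1-disubstituted acrylate releases ethylene and closes the benzo-fused seven-membered ring, the ring enforcing the C8=C9 geometry with the ester trans to the arene.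

Step 13
Reactants: 17 benzo[7]annulen-5-one ester
Product: 19 (S)-3-[3,4-bis(benzyloxy)phenyl]-1-methoxy-1-oxopropan-2-yl (7S)-3,4-bis(benzyloxy)-7-[3,4-bis(benzyloxy)phenyl]-6-diazo-5-oxo-6,7-dihydro-5H-benzo[7]annulene-8-carboxylate, via 6-trifluoroacetyl ketone 18 (not isolated)
Conditions: LiHMDS (1.1 equiv), THF, −78 °C, then CF3CO2CH2CF3 (1.3 equiv); 5% HCl; then MsN3 (1.5 equiv), Et3N (1.5 equiv), H2O (1 equiv), MeCN, rt
Reagents that add atoms: methanesulfonyl azide CS(=O)(=O)N=[N+]=[N-]
Why: In this detrifluoroacetylative (Regitz-type) diazo transfer the kinetic enolate at the only α-CH2 (C6) is trifluoroacetylated and the activated diketone takes the diazo group from the sulfonyl azide with loss of the trifluoroacetyl group, which avoids the forcing conditions of direct transfer to a simple ketone.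

Step 14
Reactants: 19 diazo ketone; 11 methyl (R)-3-[3,4-bis(benzyloxy)phenyl]-2-hydroxypropanoate
Product: 22 1-[(R)-3-[3,4-bis(benzyloxy)phenyl]-1-methoxy-1-oxopropan-2-yl] 3-[(S)-3-[3,4-bis(benzyloxy)phenyl]-1-methoxy-1-oxopropan-2-yl] (1S,2S)-7,8-bis(benzyloxy)-2-[3,4-bis(benzyloxy)phenyl]-1,2-dihydronaphthalene-1,3-dicarboxylate, via ketene 20 (not isolated), via ester enol 21 (not isolated)
Conditions: 11 (3 equiv), hν (365 nm LED), dry degassed THF, −40 °C to rt, then rt in the dark; no amine
Reagents that add atoms: none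
Why: Light absorbed by the diazo ketone expels N2 from the s-Z-locked cyclic diazo ketone with concerted 1,2-shift of the aryl carbon C4a from the carbonyl carbon to the diazo carbon, so the seven-membered ring loses one atom and becomes the 1,2-dihydronaphthalene with an exocyclic aryl(alkyl)ketene on C1 (20); the closest known reaction type is the photochemical Wolff ring contraction of cyclic 2-diazo ketones with alcohol capture of the ketene. The six-membered ring is thus not closed by a cyclisation but arises by this 1,2-shift (ring contraction), which makes the C8a–C1 bond. Alcohol 11 adds in the ketene plane to the central carbon to give ester enol 21 (the C–O bond of the C1 ester, the alcohol keeping its R configuration), and 21 tautomerises by protonation at C1. C1 is set by substrate control: in the nearly flat ring the C2 aryl group stands pseudoaxial, away from the C3 ester, and covers one face of the enol, so the proton should enter anti to it and leave the new ester cis to the aryl group (1S,2S). The step needs the aryl shift to outrun 1,2-hydride shift from C2, which the fixed s-Z geometry and direct photolysis without a metal carbenoid secure, and it needs kinetic protonation without later epimerisation of C1, which the absence of amine base, the low temperature and light that the product absorbs only weakly secure.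

Step 15
Reactants: 22 octa-O-benzyl ether
Product: 23 1-[(R)-3-(3,4-dihydroxyphenyl)-1-methoxy-1-oxopropan-2-yl] 3-[(S)-3-(3,4-dihydroxyphenyl)-1-methoxy-1-oxopropan-2-yl] (1S,2S)-2-(3,4-dihydroxyphenyl)-7,8-dihydroxy-1,2-dihydronaphthalene-1,3-dicarboxylate (CNP0237075.1)
Conditions: BCl3 (24 equiv), pentamethylbenzene (24 equiv), CH2Cl2, −78 °C; aqueous work-up
Reagents that add atoms: none
Why: BCl3 cleaves aryl benzyl ethers at −78 °C while pentamethylbenzene traps the benzyl cations, a debenzylation that is known to spare esters and conjugated alkenes and avoids hydrogenolysis, which could saturate C3=C4.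

**Compound list**

1 | 2,3-dihydroxybenzaldehyde | O=Cc1cccc(O)c1O | starting material
2 | 2,3-bis(benzyloxy)benzaldehyde | O=Cc1cccc(OCc2ccccc2)c1OCc1ccccc1 | intermediate
3 | 6-bromo-2,3-bis(benzyloxy)benzaldehyde | O=Cc1c(Br)ccc(OCc2ccccc2)c1OCc1ccccc1 | intermediate
4 | 1-[6-bromo-2,3-bis(benzyloxy)phenyl]ethanol (racemic) | CC(O)c1c(Br)ccc(OCc2ccccc2)c1OCc1ccccc1 | intermediate
5 | 1-[6-bromo-2,3-bis(benzyloxy)phenyl]ethanone | CC(=O)c1c(Br)ccc(OCc2ccccc2)c1OCc1ccccc1 | intermediate
6 | 1-[2,3-bis(benzyloxy)-6-vinylphenyl]ethanone | CC(=O)c1c(C=C)ccc(OCc2ccccc2)c1OCc1ccccc1 | intermediate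
7 | 3,4-bis(benzyloxy)benzaldehyde | O=Cc1ccc(OCc2ccccc2)c(OCc2ccccc2)c1 | starting material
8 | (E)-1-[2,3-bis(benzyloxy)-6-vinylphenyl]-3-[3,4-bis(benzyloxy)phenyl]prop-2-en-1-one | O=C(/C=C/c1ccc(OCc2ccccc2)c(OCc2ccccc2)c1)c1c(C=C)ccc(OCc2ccccc2)c1OCc1ccccc1 | intermediate
9 | (R)-3-(3,4-dihydroxyphenyl)lactic acid (danshensu) | OC(=O)[C@H](O)Cc1ccc(O)c(O)c1 | starting material
10 | methyl (R)-3-(3,4-dihydroxyphenyl)-2-hydroxypropanoate | COC(=O)[C@H](O)Cc1ccc(O)c(O)c1 | intermediate
11 | methyl (R)-3-[3,4-bis(benzyloxy)phenyl]-2-hydroxypropanoate | COC(=O)[C@H](O)Cc1ccc(OCc2ccccc2)c(OCc2ccccc2)c1 | intermediate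
12 | allyl hydrogen malonate | OC(=O)CC(=O)OCC=C | starting material
13 | allyl (S)-3-[3,4-bis(benzyloxy)phenyl]-1-methoxy-1-oxopropan-2-yl malonate | C=CCOC(=O)CC(=O)O[C@@H](Cc1ccc(OCc2ccccc2)c(OCc2ccccc2)c1)C(=O)OC | intermediate
14 | Michael adduct, (R) at the benzylic carbon, both epimers at the malonate carbon | C=CCOC(=O)C(C(=O)O[C@@H](Cc1ccc(OCc2ccccc2)c(OCc2ccccc2)c1)C(=O)OC)[C@@H](CC(=O)c1c(C=C)ccc(OCc2ccccc2)c1OCc1ccccc1)c1ccc(OCc2ccccc2)c(OCc2ccccc2)c1 | intermediate
15 | malonic half acid from 14 (allyl ester cleaved) | OC(=O)C(C(=O)O[C@@H](Cc1ccc(OCc2ccccc2)c(OCc2ccccc2)c1)C(=O)OC)[C@@H](CC(=O)c1c(C=C)ccc(OCc2ccccc2)c1OCc1ccccc1)c1ccc(OCc2ccccc2)c(OCc2ccccc2)c1 | intermediate (not isolated)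
16 | (S)-lactate ester of (3S)-3-[3,4-bis(benzyloxy)phenyl]-5-[2,3-bis(benzyloxy)-6-vinylphenyl]-2-methylene-5-oxopentanoic acid | C=C(C(=O)O[C@@H](Cc1ccc(OCc2ccccc2)c(OCc2ccccc2)c1)C(=O)OC)[C@@H](CC(=O)c1c(C=C)ccc(OCc2ccccc2)c1OCc1ccccc1)c1ccc(OCc2ccccc2)c(OCc2ccccc2)c1 | intermediate
17 | (S)-lactate ester of (7S)-3,4-bis(benzyloxy)-7-[3,4-bis(benzyloxy)phenyl]-5-oxo-6,7-dihydro-5H-benzo[7]annulene-8-carboxylic acid | COC(=O)[C@H](Cc1ccc(OCc2ccccc2)c(OCc2ccccc2)c1)OC(=O)C1=Cc2ccc(OCc3ccccc3)c(OCc3ccccc3)c2C(=O)C[C@H]1c1ccc(OCc2ccccc2)c(OCc2ccccc2)c1 | intermediate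
18 | 6-trifluoroacetyl derivative of 17 (C7 unchanged) | COC(=O)[C@H](Cc1ccc(OCc2ccccc2)c(OCc2ccccc2)c1)OC(=O)C1=Cc2ccc(OCc3ccccc3)c(OCc3ccccc3)c2C(=O)C(C(=O)C(F)(F)F)[C@H]1c1ccc(OCc2ccccc2)c(OCc2ccccc2)c1 | intermediate (not isolated)
19 | (S)-lactate ester of (7S)-3,4-bis(benzyloxy)-7-[3,4-bis(benzyloxy)phenyl]-6-diazo-5-oxo-6,7-dihydro-5H-benzo[7]annulene-8-carboxylic acid | COC(=O)[C@H](Cc1ccc(OCc2ccccc2)c(OCc2ccccc2)c1)OC(=O)C1=Cc2ccc(OCc3ccccc3)c(OCc3ccccc3)c2C(=O)C(=[N+]=[N-])[C@H]1c1ccc(OCc2ccccc2)c(OCc2ccccc2)c1 | intermediate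
20 | ketene: 1-(oxomethylidene)-1,2-dihydronaphthalene 3-carboxylate, aryl-bearing carbon as in 19 | COC(=O)[C@H](Cc1ccc(OCc2ccccc2)c(OCc2ccccc2)c1)OC(=O)C1=Cc2ccc(OCc3ccccc3)c(OCc3ccccc3)c2C(=C=O)[C@H]1c1ccc(OCc2ccccc2)c(OCc2ccccc2)c1 | intermediate (not isolated)
21 | ester enol formed from 20 and 11 (enol geometry not defined) | COC(=O)[C@H](Cc1ccc(OCc2ccccc2)c(OCc2ccccc2)c1)OC(=O)C1=Cc2ccc(OCc3ccccc3)c(OCc3ccccc3)c2C(=C(O)O[C@H](Cc2ccc(OCc3ccccc3)c(OCc3ccccc3)c2)C(=O)OC)[C@H]1c1ccc(OCc2ccccc2)c(OCc2ccccc2)c1 | intermediate (not isolated)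
22 | octa-O-benzyl ether of the target, (1S,2S), 1-ester (R)-lactate, 3-ester (S)-lactate | COC(=O)[C@H](Cc1ccc(OCc2ccccc2)c(OCc2ccccc2)c1)OC(=O)C1=Cc2ccc(OCc3ccccc3)c(OCc3ccccc3)c2[C@@H](C(=O)O[C@H](Cc2ccc(OCc3ccccc3)c(OCc3ccccc3)c2)C(=O)OC)[C@H]1c1ccc(OCc2ccccc2)c(OCc2ccccc2)c1 | intermediate
23 | CNP0237075.1 | COC(=O)[C@H](Cc1ccc(O)c(O)c1)OC(=O)C1=Cc2ccc(O)c(O)c2[C@@H](C(=O)O[C@H](Cc2ccc(O)c(O)c2)C(=O)OC)[C@H]1c1ccc(O)c(O)c1 | target

**Count**

Total step count: 15.
Longest linear sequence: 12 steps (steps 1–6 and 10–15).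

**Steps most likely to fail**

Step 14. The hindered aryl(alkyl)ketene may be captured too slowly by a secondary α-hydroxy ester, so that dimerisation or adventitious hydration competes. The face of protonation at C1 may also be eroded by the hydroxy ester's own facial preference, or by later epimerisation of the benzylic, ester-activated C1–H to the trans isomer. The fallback sets out from 19. The photolysis is run in THF/water, so that water, a small and fast trap, intercepts ketene 20 and protonation anti to the C2 aryl group gives (1S,2S)-7,8-bis(benzyloxy)-2-[3,4-bis(benzyloxy)phenyl]-3-{[(S)-3-[3,4-bis(benzyloxy)phenyl]-1-methoxy-1-oxopropan-2-yl]oxycarbonyl}-1,2-dihydronaphthalene-1-carboxylic acid F1. In parallel, alcohol 11 is inverted by Mitsunobu reaction with 4-nitrobenzoic acid (PPh3, DIAD) to methyl (S)-3-[3,4-bis(benzyloxy)phenyl]-2-(4-nitrobenzoyloxy)propanoate F2, and K2CO3 in MeOH at 0 °C removes the nitrobenzoate to give methyl (S)-3-[3,4-bis(benzyloxy)phenyl]-2-hydroxypropanoate F3. Mitsunobu coupling of F1 with F3 (PPh3, DIAD, THF) then makes the C1 ester by SN2 attack of the carboxylate on the activated alcohol with inversion (S to R). The acid is not activated, so C1 cannot enolise, and the route is rejoined at 22.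

Step 10. Conjugate addition to the electron-rich, 2',6'-disubstituted chalcone may be slow, and the hydrogen-bonding catalyst may discriminate the faces poorly. The fallback replaces catalyst control by separation of diastereomers and sets out from 8 and 13. DBU (10 mol%) in THF gives the C7-epimeric Michael adduct F4. Steps 11 and 12 run on the mixture lead through the C7-epimeric malonic half acid F5 and the C7-epimeric α-methylene ester F6 to 17 and its (7R)-epimer F7. These two are diastereomers because of the (S)-lactate and are separated by chromatography or crystallisation; the route is rejoined at 17.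

Step 12. The Ru carbene may stall by chelation to the neighbouring ketone, closure onto the 1,1-disubstituted electron-poor alkene may be slow, and Ru hydrides may move the double bonds. The fallback replaces metathesis by condensation and sets out from 14. The deallylation of step 11 is stopped at half acid 15 (Pd(PPh3)4, morpholine, THF, rt, acidic work-up). Lemieux–Johnson cleavage of the styrene (OsO4 cat., NaIO4, 2,6-lutidine, dioxane/H2O) gives the 2-formylaryl malonic half acid F8. Intramolecular Knoevenagel–Doebner condensation (piperidine cat., pyridine, 80 °C) adds the malonate carbon to the aldehyde and, by decarboxylative dehydration, closes the seven-membered ring; the route is rejoined at 17.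

**Further compounds**

F1 | step 14 | (1S,2S)-7,8-bis(benzyloxy)-2-[3,4-bis(benzyloxy)phenyl]-3-{[(S)-3-[3,4-bis(benzyloxy)phenyl]-1-methoxy-1-oxopropan-2-yl]oxycarbonyl}-1,2-dihydronaphthalene-1-carboxylic acid | COC(=O)[C@H](Cc1ccc(OCc2ccccc2)c(OCc2ccccc2)c1)OC(=O)C1=Cc2ccc(OCc3ccccc3)c(OCc3ccccc3)c2[C@@H](C(O)=O)[C@H]1c1ccc(OCc2ccccc2)c(OCc2ccccc2)c1
F2 | step 14 | methyl (S)-3-[3,4-bis(benzyloxy)phenyl]-2-(4-nitrobenzoyloxy)propanoate | COC(=O)[C@H](Cc1ccc(OCc2ccccc2)c(OCc2ccccc2)c1)OC(=O)c1ccc(cc1)[N+](=O)[O-]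
F3 | step 14 | methyl (S)-3-[3,4-bis(benzyloxy)phenyl]-2-hydroxypropanoate | COC(=O)[C@@H](O)Cc1ccc(OCc2ccccc2)c(OCc2ccccc2)c1
F4 | step 10 | C7-epimeric Michael adduct (14 and its epimer at the benzylic carbon) | C=CCOC(=O)C(C(=O)O[C@@H](Cc1ccc(OCc2ccccc2)c(OCc2ccccc2)c1)C(=O)OC)C(CC(=O)c1c(C=C)ccc(OCc2ccccc2)c1OCc1ccccc1)c1ccc(OCc2ccccc2)c(OCc2ccccc2)c1
F5 | step 10 | C7-epimeric malonic half acid (15 and its epimer) | OC(=O)C(C(=O)O[C@@H](Cc1ccc(OCc2ccccc2)c(OCc2ccccc2)c1)C(=O)OC)C(CC(=O)c1c(C=C)ccc(OCc2ccccc2)c1OCc1ccccc1)c1ccc(OCc2ccccc2)c(OCc2ccccc2)c1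
F6 | step 10 | C7-epimeric α-methylene ester (16 and its epimer) | C=C(C(=O)O[C@@H](Cc1ccc(OCc2ccccc2)c(OCc2ccccc2)c1)C(=O)OC)C(CC(=O)c1c(C=C)ccc(OCc2ccccc2)c1OCc1ccccc1)c1ccc(OCc2ccccc2)c(OCc2ccccc2)c1
F7 | step 10 | (7R)-epimer of 17 | COC(=O)[C@H](Cc1ccc(OCc2ccccc2)c(OCc2ccccc2)c1)OC(=O)C1=Cc2ccc(OCc3ccccc3)c(OCc3ccccc3)c2C(=O)C[C@@H]1c1ccc(OCc2ccccc2)c(OCc2ccccc2)c1
F8 | step 12 | 2-formylaryl malonic half acid (15 with the vinyl group cleaved to CHO) | OC(=O)C(C(=O)O[C@@H](Cc1ccc(OCc2ccccc2)c(OCc2ccccc2)c1)C(=O)OC)[C@@H](CC(=O)c1c(C=O)ccc(OCc2ccccc2)c1OCc1ccccc1)c1ccc(OCc2ccccc2)c(OCc2ccccc2)c1
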